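The earlier runs and the new flask were generated by integration on assumed constants; scatter was added.

The vessel is a closed, stirred slurry: solid substrate goes into solution, meets the coupling partner and gives the target. We want the end amount in four new flasks with different partner charges.

| flask | solid substrate | coupling partner | remark | time |
|---|---|---|---|---|
| ochre | 0.28 M | 0.25 M | run made earlier |  |
| green | 0.28 M | 1 M | run made earlier |  |
| birch | 0.28 M | 0.300 M |  | 50 min |
| oak | 0.28 M | 0.500 M |  | 50 min |
| ash | 0.28 M | 0.800 M |  | 50 min |
| larch | 0.28 M | 1.20 M |  | 50 min |

| run | time / min | target / % | solid substrate / % |
|---|---|---|---|
| ochre | 3.00 | 7 | 92 |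
| ochre | 8.00 | 23 | 71 |
| ochre | 15.0 | 41 | 49 |
| ochre | 25.0 | 72 | 18 |
| ochre | 40.0 | 80 | 0 |
| green | 3.00 | 6 | 88 |
| green | 5.00 | 14 | 80 |
| green | 10.0 | 28 | 63 |
| green | 20.0 | 60 | 28 |
| green | 40.0 | 90 | 0 |

(each reading ± 2 percentage points)

- amount of target at the end, in percent of the solid substrate charged for birch, oak, ash, larch, in this order
- how that number moves from the first to the last of them (rises, then falls / rises all the way / falls all the way / falls, then rises / hardly changes)

- solid, in amounts per volume of the solution: solid substrate
- the earlier runs were read with a standard deviation of 2 percentage points
- at the start none of the solid substrate is in solution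
- "hardly changes" means that all values lie within two and a half points (for a concentration: within two and a half percent of the largest)

Which number has to be known well? Take time first. From ochre to green the partner rose by 0.602 powers of ten, yet the fall of the solid between the first and fourth readings, as read, quickened by 0.0209. Both runs read 0% solid at 40.0 min, which is earlier than the 50 min asked, so a modest error in pace barely touches the end.

Next, the partner charge. Ochre's partner covers 89.3% of the substrate, but even birch covers 107%, and the new charges all exceed the substrate, making the solid substrate the limiting reagent. By our reckoning, the exact charge among these four flasks matters little.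

That leaves the split between target and side product, where a reading off by 2 percentage points moves the answer by the same 2 points. Green's end reading of 90%, if the rest is side product, gives a branch ratio of 9.00, the target formed per unit of side product, a selectivity factor. That is 0.954 powers of ten, and it gives a yield of 90.0%. If the side path also takes partner one for one, ochre should reach 80.4%, and it read 80%. We commit to 90.0% in each new flask.

The forecast agrees, at 90%, 90%, 90% and 90%, with the shape hardly changes: “Selectivity therefore does not depend on partner concentration”.

The flask gives 90.1%, 90.2%, 90.2% and 90.2%, so the row hardly changes.

    starting material + coupling partner → intermediate + released group (k = 9.61 M⁻¹ min⁻¹)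
    intermediate → target (k = 1.53 min⁻¹)
    intermediate → side product (k = 0.167 min⁻¹)
    solid substrate ⇌ starting material, rate k4*(cs4 - [starting material]) while solid is left; crystals form when [starting material] > cs4 (solubility = 0.160 M, k = 0.0639 min⁻¹)

In birch, half of the dissolving was done by 14.1 min, and at 25.0 min 12.3% was still solid while the intermediate stood at 1.76%; its half-life toward target by that step was 0.45 min at 14.1 min. At 50.0 min birch held 90.1% target and 9.83% side product, a ratio of 9.17 beside our branch ratio of 9.00, with 6.7% of its partner left. In larch at 25.0 min, with 9.29% still solid, target over side product already stood at 9.16.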